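**Plan**

- Cuts: the sixteen O–benzyl bonds; the interflavan bond C4(unit 2)–C8(unit 3); in unit 2 the ring C bond O1–C2, the C2–C3 epoxide oxygen, the C3–C4 bond, the C4–C4a bond and the C8–C4(unit 1) bond; the lower dimer (units 3–4) at its own C4–C8 bond.
- Forward: units 1, 3 and 4 are (−)-epicatechin with rings A, B and C intact. Ring A of unit 2 enters as 3,5-bis(benzyloxy)phenol, whose free OH (the future O1) lies between the two ortho carbons that become C8 and C4a, so the link to unit 1 and the C4 carbon are both placed ortho to it. Ring B with C2–C3 of unit 2 arrives as an arylalkyne; ring C of unit 2 is closed last, then the unit 1–2 and unit 3–4 halves are joined and the benzyl groups removed.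
- Enabling feature: in unit 2, O1 on C8a of ring A is one atom from C4a, and C2 is benzylic to ring B with its para oxygen. A C2–C3 cis-epoxide is therefore opened at C2 by the O1 phenol in a 6-endo sense with inversion, which gives the 2,3-cis ring C, the 3-OH and a 4-OH leaving group together.
- Stereochemistry: units 1, 3 and 4 from the chiral pool; the C4 carbinol of unit 2 by ligand-controlled alkynylation, relayed to C3 and C2 by hydroxyl-directed epoxidation of the Z-alkene (allylic 1,3-strain) and to the ring C2 by inversion; all 4β centres by attack trans to the 3-OH on flavan-4-yl cations (the auxiliary C4 carbinol is erased there).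

Key step: step 11

Assumption: in step 8 the (R,R)-ligand–zinc catalyst is taken to deliver the alkynyl group to the Re face of the aldehyde (O > aryl > H); should the sense be opposite, the (S,S)-ligand is used and nothing else changes.

**Route**

Step 1
Reactants: 1 (−)-epicatechin
Product: 2 5,7,3',4'-tetra-O-benzyl-(−)-epicatechin
Conditions: BnBr (4.4 equiv), K2CO3, DMF, 0 °C to rt
Reagents that add atoms: benzyl bromide, BrCc1ccccc1
Why: Williamson etherification of the four phenols only, since K2CO3 does not deprotonate the secondary 3-OH, and no stereocentre is touched.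

Step 2
Reactants: 2 5,7,3',4'-tetra-O-benzyl-(−)-epicatechin
Product: 3 (2R,3R,4S)-4-(2-ethoxyethoxy) derivative of 2
Conditions: DDQ, 2-ethoxyethanol, CH2Cl2, rt
Reagents that add atoms: 2-ethoxyethanol, CCOCCO
Why: DDQ benzylic C–H oxidation (hydride abstraction) at C4 should give a ring A-stabilised cation that the alcohol captures trans to the 3-OH, placing the alkoxy group 4β.

Step 3
Reactants: 3 4β-(2-ethoxyethoxy) electrophile; 2 5,7,3',4'-tetra-O-benzyl-(−)-epicatechin (4 equiv)
Product: 4 octa-O-benzyl epicatechin-(4β→8)-epicatechin (benzylated lower dimer, units 3–4)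
Conditions: Me3SiOTf (cat.), CH2Cl2, −78 °C
Reagents that add atoms: none
Why: Lewis acid-mediated Friedel–Crafts interflavan coupling in which the 4-alkoxy group ionises to the flavan-4-yl cation and C8 of excess 2 attacks trans to the 3-OH, which should give the 4β→8 bond and suppress oligomerisation.

Step 4
Reactants: 3 4β-(2-ethoxyethoxy) electrophile; 5 3,5-bis(benzyloxy)phenol (4 equiv)
Product: 6 tetra-O-benzylepicatechin bearing a 4β-[2-hydroxy-4,6-bis(benzyloxy)phenyl] group
Conditions: Me3SiOTf (cat.), CH2Cl2/THF, −78 to −40 °C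
Reagents that add atoms: none
Why: Friedel–Crafts C-arylation of the same cation, expected at the carbon ortho to the free OH (less hindered than the carbon between two benzyloxy groups and statistically doubled), trans to the 3-OH (4β), with excess phenol preventing double alkylation.

Step 5
Reactants: 6 unit 1–phenol adduct
Product: 7 4,6-bis(benzyloxy)-2-hydroxy-3-(unit 1 flavan-4β-yl)benzaldehyde
Conditions: MgCl2, Et3N, (CH2O)n, MeCN, reflux
Reagents that add atoms: formaldehyde (as paraformaldehyde), C=O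
Why: Casnati–Skattebøl ortho-formylation, in which the magnesium phenoxide delivers formaldehyde only to the one free ortho carbon (future C4a) and a second formaldehyde oxidises the hydroxymethyl group; the phenol-free ring A of unit 1 cannot react.

Step 6
Reactants: 7 salicylaldehyde
Product: 8 2-(allyloxy)-4,6-bis(benzyloxy)-3-(unit 1 flavan-4β-yl)benzaldehyde
Conditions: allyl bromide, Cs2CO3, DMF, 40 °C
Reagents that add atoms: allyl bromide, C=CCBr
Why: Williamson O-allylation of the phenoxide masks the future O1 through the organometallic and oxidation steps with a group that zerovalent palladium later removes under neutral conditions.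

Step 7
Reactants: 9 3,4-bis(benzyloxy)benzaldehyde
Product: 10 4-ethynyl-1,2-bis(benzyloxy)benzene
Conditions: dimethyl (1-diazo-2-oxopropyl)phosphonate, K2CO3, MeOH/THF, rt
Reagents that add atoms: dimethyl (1-diazo-2-oxopropyl)phosphonate, CC(=O)C(=[N+]=[N-])P(=O)(OC)OC
Why: Ohira–Bestmann (Seyferth–Gilbert) homologation converts the aldehyde into the terminal alkyne in one step under mild base that benzyl ethers tolerate.

Step 8
Reactants: 8 O-allyl aldehyde; 10 arylalkyne (3 equiv)
Product: 11 (R)-propargylic alcohol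
Conditions: Me2Zn (3 equiv), (R,R)-ProPhenol [2,6-bis{[(R)-2-(hydroxydiphenylmethyl)pyrrolidin-1-yl]methyl}-4-methylphenol] (20 mol %), Ph3P=O, toluene, 0 °C to rt
Reagents that add atoms: none
Why: Catalytic enantioselective addition of a zinc alkynylide to an aromatic aldehyde forms the C3–C4 bond, and ligand-controlled Re-face attack should set the (R)-carbinol that later directs the epoxidation.

Step 9
Reactants: 11 (R)-propargylic alcohol
Product: 12 (R,Z)-allylic alcohol
Conditions: H2 (1 atm), Ni2B (from Ni(OAc)2·4H2O and NaBH4, cat.), ethylenediamine, EtOH/THF, rt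
Reagents that add atoms: none
Why: Syn semihydrogenation of the alkyne on amine-poisoned Ni2B should give the Z-alkene while sparing the benzyl ethers and the terminal alkene of the allyl ether.

Step 10
Reactants: 12 (R,Z)-allylic alcohol
Product: 13 threo cis-epoxy alcohol (O1 allyl ether)
Conditions: dimethyldioxirane (acetone solution diluted with CH2Cl2), −30 °C
Reagents that add atoms: dimethyldioxirane, CC1(C)OO1
Why: Hydroxyl-directed (Henbest-type) epoxidation in which allylic 1,3-strain of the Z-alkene holds the C4–H in the alkene plane, so the hydrogen-bonded oxidant adds syn to the OH and anti to the bulky ring A aryl to give the threo cis-epoxide, and the neutral dioxirane spares the acid-labile aryl epoxide.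

Step 11
Reactants: 13 threo cis-epoxy alcohol (O1 allyl ether)
Product: 15 unit 1–unit 2 flavan-3,4-diol (2R,3R,4S in unit 2), via free phenol epoxy alcohol 14 (not isolated)
Conditions: Pd(PPh3)4 (5 mol %), morpholine (3 equiv), degassed THF, 0 °C to rt
Reagents that add atoms: none
Why: Zerovalent palladium ionises the aryl allyl ether (Tsuji–Trost deallylation, the allyl group passing to morpholine) and frees the C8a–OH of ring A in unit 2, whose oxygen then attacks the benzylic epoxide carbon (future C2) from the side opposite the oxirane C–O bond in an intramolecular SN2-type opening. The closest known reaction type is the cyclisation of 2-(2-hydroxybenzyl)-3-aryloxiranes to flavan-3-ols. Ring C is closed in the 6-endo-tet mode; the 5-exo alternative at C3 is disfavoured because C3 is not benzylic and is flanked by the oxygenated, aryl-bearing C4. C2 is set by inversion of the epoxide carbon, so the cis-epoxide gives the 2,3-cis ring, while C3 keeps its epoxide configuration and becomes the 3-OH; both descend from the C4 carbinol through the directed epoxidation. The step needs endo regioselectivity and clean inversion without a free benzylic cation: the para benzyloxy group of ring B activates C2 toward a loose SN2 transition state, and the amine-buffered, Lewis acid-free medium with the nucleophile held over C2 should prevent ionisation and epimerisation.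

Step 12
Reactants: 15 unit 1–unit 2 flavan-3,4-diol; 4 octa-O-benzyl epicatechin-(4β→8)-epicatechin (3 equiv)
Product: 16 hexadeca-O-benzyl epicatechin tetramer
Conditions: Me3SiOTf (cat.), 4 Å molecular sieves, CH2Cl2, −78 to −30 °C
Reagents that add atoms: none
Why: Friedel–Crafts interflavan coupling in which the 4-OH of unit 2 ionises with loss of water (taken up by the sieves) to a ring A-stabilised flavan-4-yl cation, which erases the auxiliary C4 configuration, and C8 of the upper unit of excess 4 attacks trans to the 3-OH, which should give the third 4β→8 bond.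

Step 13
Reactants: 16 hexadeca-O-benzyl epicatechin tetramer
Product: 17 epicatechin-(4β→8)-epicatechin-(4β→8)-epicatechin-(4β→8)-epicatechin (the target)
Conditions: H2 (1 atm), Pd(OH)2/C, THF/MeOH/H2O, rt
Reagents that add atoms: none
Why: Catalytic hydrogenolysis of the sixteen benzyl aryl ethers under neutral conditions should leave the interflavan bonds and all stereocentres untouched.

**Compound list**

1 | (−)-epicatechin, (2R,3R)-2-(3,4-dihydroxyphenyl)chromane-3,5,7-triol | Oc1cc(O)c2c(c1)O[C@H](c1ccc(O)c(O)c1)[C@H](O)C2 | starting material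

2 | 5,7,3',4'-tetra-O-benzyl-(−)-epicatechin, (2R,3R)-5,7-bis(benzyloxy)-2-[3,4-bis(benzyloxy)phenyl]chroman-3-ol | c1ccccc1COc1cc(OCc3ccccc3)c2c(c1)O[C@H](c1ccc(OCc3ccccc3)c(OCc3ccccc3)c1)[C@H](O)C2 | intermediate

3 | (2R,3R,4S)-5,7-bis(benzyloxy)-2-[3,4-bis(benzyloxy)phenyl]-4-(2-ethoxyethoxy)chroman-3-ol (4β-alkoxy, 3,4-trans) | c1ccccc1COc1cc(OCc3ccccc3)c2c(c1)O[C@H](c1ccc(OCc3ccccc3)c(OCc3ccccc3)c1)[C@H](O)[C@H]2OCCOCC | intermediate

4 | octa-O-benzyl epicatechin-(4β→8)-epicatechin, tetra-O-benzylepicatechin-(4β→8)-tetra-O-benzylepicatechin, both 3-OH free | c1ccccc1COc1cc(OCc3ccccc3)c2c(c1)O[C@H](c1ccc(OCc3ccccc3)c(OCc3ccccc3)c1)[C@H](O)[C@H]2c1c(OCc3ccccc3)cc(OCc3ccccc3)c2c1O[C@H](c1ccc(OCc3ccccc3)c(OCc3ccccc3)c1)[C@H](O)C2 | intermediate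

5 | 3,5-bis(benzyloxy)phenol | Oc1cc(OCc2ccccc2)cc(OCc2ccccc2)c1 | starting material

6 | (2R,3R)-tetra-O-benzylepicatechin carrying at C4 (4β, trans to 3-OH) a 2-hydroxy-4,6-bis(benzyloxy)phenyl group | c1ccccc1COc1cc(OCc3ccccc3)c2c(c1)O[C@H](c1ccc(OCc3ccccc3)c(OCc3ccccc3)c1)[C@H](O)[C@H]2c1c(OCc3ccccc3)cc(OCc3ccccc3)cc1O | intermediate

7 | 4,6-bis(benzyloxy)-2-hydroxy-3-[(2R,3R)-tetra-O-benzylepicatechin-4β-yl]benzaldehyde | c1ccccc1COc1cc(OCc3ccccc3)c2c(c1)O[C@H](c1ccc(OCc3ccccc3)c(OCc3ccccc3)c1)[C@H](O)[C@H]2c1c(OCc3ccccc3)cc(OCc3ccccc3)c(C=O)c1O | intermediate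

8 | 2-(allyloxy)-4,6-bis(benzyloxy)-3-[(2R,3R)-tetra-O-benzylepicatechin-4β-yl]benzaldehyde | c1ccccc1COc1cc(OCc3ccccc3)c2c(c1)O[C@H](c1ccc(OCc3ccccc3)c(OCc3ccccc3)c1)[C@H](O)[C@H]2c1c(OCc3ccccc3)cc(OCc3ccccc3)c(C=O)c1OCC=C | intermediate

9 | 3,4-bis(benzyloxy)benzaldehyde | O=Cc1ccc(OCc2ccccc2)c(OCc2ccccc2)c1 | starting material

10 | 4-ethynyl-1,2-bis(benzyloxy)benzene | C#Cc1ccc(OCc2ccccc2)c(OCc2ccccc2)c1 | intermediate

11 | (R)-1-{2-(allyloxy)-4,6-bis(benzyloxy)-3-[(2R,3R)-tetra-O-benzylepicatechin-4β-yl]phenyl}-3-[3,4-bis(benzyloxy)phenyl]prop-2-yn-1-ol | c1ccccc1COc1cc(OCc3ccccc3)c2c(c1)O[C@H](c1ccc(OCc3ccccc3)c(OCc3ccccc3)c1)[C@H](O)[C@H]2c1c(OCc3ccccc3)cc(OCc3ccccc3)c([C@H](O)C#Cc2ccc(OCc3ccccc3)c(OCc3ccccc3)c2)c1OCC=C | intermediate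

12 | (R,Z)-1-{2-(allyloxy)-4,6-bis(benzyloxy)-3-[(2R,3R)-tetra-O-benzylepicatechin-4β-yl]phenyl}-3-[3,4-bis(benzyloxy)phenyl]prop-2-en-1-ol | c1ccccc1COc1cc(OCc3ccccc3)c2c(c1)O[C@H](c1ccc(OCc3ccccc3)c(OCc3ccccc3)c1)[C@H](O)[C@H]2c1c(OCc3ccccc3)cc(OCc3ccccc3)c([C@H](O)/C=C\c2ccc(OCc3ccccc3)c(OCc3ccccc3)c2)c1OCC=C | intermediate

13 | (S)-{2-(allyloxy)-4,6-bis(benzyloxy)-3-[(2R,3R)-tetra-O-benzylepicatechin-4β-yl]phenyl}[(2R,3S)-3-(3,4-bis(benzyloxy)phenyl)oxiran-2-yl]methanol (cis-epoxide, threo to the carbinol) | c1ccccc1COc1cc(OCc3ccccc3)c2c(c1)O[C@H](c1ccc(OCc3ccccc3)c(OCc3ccccc3)c1)[C@H](O)[C@H]2c1c(OCc3ccccc3)cc(OCc3ccccc3)c([C@H](O)[C@H]4O[C@H]4c2ccc(OCc3ccccc3)c(OCc3ccccc3)c2)c1OCC=C | intermediate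

14 | (S)-{4,6-bis(benzyloxy)-2-hydroxy-3-[(2R,3R)-tetra-O-benzylepicatechin-4β-yl]phenyl}[(2R,3S)-3-(3,4-bis(benzyloxy)phenyl)oxiran-2-yl]methanol (free phenol, not isolated) | c1ccccc1COc1cc(OCc3ccccc3)c2c(c1)O[C@H](c1ccc(OCc3ccccc3)c(OCc3ccccc3)c1)[C@H](O)[C@H]2c1c(OCc3ccccc3)cc(OCc3ccccc3)c([C@H](O)[C@H]4O[C@H]4c2ccc(OCc3ccccc3)c(OCc3ccccc3)c2)c1O | intermediate

15 | tetra-O-benzylepicatechin-(4β→8)-[(2R,3R,4S)-5,7,3',4'-tetra-O-benzylflavan-3,4-diol] (unit 2: 2,3-cis, 3,4-trans, 4β-OH) | c1ccccc1COc1cc(OCc3ccccc3)c2c(c1)O[C@H](c1ccc(OCc3ccccc3)c(OCc3ccccc3)c1)[C@H](O)[C@H]2c1c(OCc3ccccc3)cc(OCc3ccccc3)c2c1O[C@H](c1ccc(OCc3ccccc3)c(OCc3ccccc3)c1)[C@H](O)[C@H]2O | intermediate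

16 | hexadeca-O-benzyl epicatechin tetramer (all phenols benzylated, four 3-OH free, three 4β→8 bonds) | c1ccccc1COc1cc(OCc3ccccc3)c2c(c1)O[C@H](c1ccc(OCc3ccccc3)c(OCc3ccccc3)c1)[C@H](O)[C@H]2c1c(OCc3ccccc3)cc(OCc3ccccc3)c2c1O[C@H](c1ccc(OCc3ccccc3)c(OCc3ccccc3)c1)[C@H](O)[C@H]2c1c(OCc3ccccc3)cc(OCc3ccccc3)c2c1O[C@H](c1ccc(OCc3ccccc3)c(OCc3ccccc3)c1)[C@H](O)[C@H]2c1c(OCc3ccccc3)cc(OCc3ccccc3)c2c1O[C@H](c1ccc(OCc3ccccc3)c(OCc3ccccc3)c1)[C@H](O)C2 | intermediate

17 | epicatechin-(4β→8)-epicatechin-(4β→8)-epicatechin-(4β→8)-epicatechin, the all-(4β→8)-linked epicatechin tetramer | Oc1cc(O)c2c(c1)O[C@H](c1ccc(O)c(O)c1)[C@H](O)[C@H]2c1c(O)cc(O)c2c1O[C@H](c1ccc(O)c(O)c1)[C@H](O)[C@H]2c1c(O)cc(O)c2c1O[C@H](c1ccc(O)c(O)c1)[C@H](O)[C@H]2c1c(O)cc(O)c2c1O[C@H](c1ccc(O)c(O)c1)[C@H](O)C2 | target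

**Step count and risks**

Total step count: 13. Longest linear sequence: 11 steps (steps 1, 2, 4, 5, 6, 8, 9, 10, 11, 12, 13).

Steps most likely to fail:

Step 11. The benzylic C–O bond of the epoxide may ionise before the phenol closes, which would erode the cis relationship at C2–C3; closure may also occur in the 5-exo sense at C3, or the palladium catalyst may isomerise the aryl epoxide. Fallback: this sets out from 4 and returns at 16, taking ring C of unit 2 intact from epicatechin. Benzylic oxidation of 4 at the free C4 methylene of its lower unit (DDQ, 2-ethoxyethanol, CH2Cl2) should give the dimeric 4β-(2-ethoxyethoxy) electrophile F1. Me3SiOTf-mediated coupling of this with a second portion of 4 in excess should then give 16.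

Step 10. The electron-rich aryl epoxide may be opened by traces of acid or on work-up before the phenol is freed, and facial selectivity may erode if the hydrogen-bond delivery is weak. Fallback: this sets out from 12 and returns at 15, so that the epoxide never accumulates. The allyl group is removed first (Pd(PPh3)4, morpholine, THF) to give the free phenol Z-allylic alcohol F2. Epoxidation with Ti(OiPr)4 and t-BuOOH (CH2Cl2, −20 °C), in which titanium binds both the allylic alkoxide and the phenoxide, should deliver oxygen to the alkoxide face and have the epoxide captured at once by the neighbouring phenol.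

Step 8. Addition to the hindered, electron-rich aldehyde may be slow and the facial selectivity poor. Fallback: this sets out from 8 and returns at 11, with the carbinol configuration set by reduction rather than by addition. The lithium acetylide of 10 (n-BuLi, THF, −78 °C) is added to 8 to give the propargylic alcohol epimer mixture F3. Oxidation with MnO2 (CH2Cl2) should give the ynone F4, and Corey–Bakshi–Shibata reduction ((S)-Me-CBS oxazaborolidine, BH3·SMe2, −40 °C), with the disubstituted aryl group as the large substituent, should give 11.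

**Further compounds**

F1 | step 11 | tetra-O-benzylepicatechin-(4β→8)-[(2R,3R,4S)-5,7,3',4'-tetra-O-benzyl-4-(2-ethoxyethoxy)flavan-3-ol] | c1ccccc1COc1cc(OCc3ccccc3)c2c(c1)O[C@H](c1ccc(OCc3ccccc3)c(OCc3ccccc3)c1)[C@H](O)[C@H]2c1c(OCc3ccccc3)cc(OCc3ccccc3)c2c1O[C@H](c1ccc(OCc3ccccc3)c(OCc3ccccc3)c1)[C@H](O)[C@H]2OCCOCC

F2 | step 10 | (R,Z)-1-{4,6-bis(benzyloxy)-2-hydroxy-3-[(2R,3R)-tetra-O-benzylepicatechin-4β-yl]phenyl}-3-[3,4-bis(benzyloxy)phenyl]prop-2-en-1-ol | c1ccccc1COc1cc(OCc3ccccc3)c2c(c1)O[C@H](c1ccc(OCc3ccccc3)c(OCc3ccccc3)c1)[C@H](O)[C@H]2c1c(OCc3ccccc3)cc(OCc3ccccc3)c([C@H](O)/C=C\c2ccc(OCc3ccccc3)c(OCc3ccccc3)c2)c1O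

F3 | step 8 | 1-{2-(allyloxy)-4,6-bis(benzyloxy)-3-[(2R,3R)-tetra-O-benzylepicatechin-4β-yl]phenyl}-3-[3,4-bis(benzyloxy)phenyl]prop-2-yn-1-ol, mixture of carbinol epimers | c1ccccc1COc1cc(OCc3ccccc3)c2c(c1)O[C@H](c1ccc(OCc3ccccc3)c(OCc3ccccc3)c1)[C@H](O)[C@H]2c1c(OCc3ccccc3)cc(OCc3ccccc3)c(C(O)C#Cc2ccc(OCc3ccccc3)c(OCc3ccccc3)c2)c1OCC=C

F4 | step 8 | 1-{2-(allyloxy)-4,6-bis(benzyloxy)-3-[(2R,3R)-tetra-O-benzylepicatechin-4β-yl]phenyl}-3-[3,4-bis(benzyloxy)phenyl]prop-2-yn-1-one | c1ccccc1COc1cc(OCc3ccccc3)c2c(c1)O[C@H](c1ccc(OCc3ccccc3)c(OCc3ccccc3)c1)[C@H](O)[C@H]2c1c(OCc3ccccc3)cc(OCc3ccccc3)c(C(=O)C#Cc2ccc(OCc3ccccc3)c(OCc3ccccc3)c2)c1OCC=C
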